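The seven-membered dioxepinone (ring C) is opened at the bond between its ester oxygen and the ring B carbon that lies between the hydroxymethyl-bearing carbon and the ether-bearing carbon. The key step exploits the ring B phenol, which sits para to the diaryl ether oxygen. Oxidation with a trivalent iodine reagent lets the ring A carboxylic acid add to the ether-bearing carbon as a spiro lactone ketal, and an acid-driven 1,2-acyloxy shift to the adjacent CH carbon then closes ring C with rearomatisation. The precursor is diaryl ether acid 16, made by SNAr between a 2-fluoroisophthalate and a phthalide derived from a symmetric hydroquinone.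

Key step: step 11

Remark: the target has no stereocentre, so no stereocontrol is needed. Ring A is the methyl-bearing benzoate ring, ring B the benzene ring fused to the five-membered lactone (phthalide numbering is used for its fragments), ring C the seven-membered lactone. Diethyl 2,5-dihydroxyterephthalate (1) and 3-fluoro-5-methylphenol (8) are assumed to be commercial.

Step 1
Reactants: 1 diethyl 2,5-dihydroxyterephthalate
Product: 2 diethyl 2,5-bis(methoxymethoxy)benzene-1,4-dicarboxylate
Conditions: NaH, MOMCl, DMF, 0 °C to rt
Reagents that add atoms: chloromethyl methyl ether, COCCl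
Why: Williamson O-alkylation: NaH fully deprotonates both ester-chelated phenols and the phenoxides displace chloride from the α-chloro ether, masking the hydroquinone as MOM acetals that later direct lithiation.

Step 2
Reactants: 2 diethyl 2,5-bis(methoxymethoxy)benzene-1,4-dicarboxylate
Product: 3 [2,5-bis(methoxymethoxy)-1,4-phenylene]dimethanol
Conditions: LiAlH4, THF, 0 °C to rt; aqueous potassium sodium tartrate (KNaC4H4O6) work-up
Reagents that add atoms: none
Why: LiAlH4 reduction of both aryl esters to primary benzylic alcohols, to which the MOM acetals are inert, should give the C2-symmetric diol.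

Step 3
Reactants: 3 [2,5-bis(methoxymethoxy)-1,4-phenylene]dimethanol
Product: 6 4,7-dihydroxy-6-(hydroxymethyl)-2-benzofuran-1(3H)-one, via trilithiated diol 4 (not isolated), via hydroxy acid 5 (not isolated)
Conditions: n-BuLi (3.3 equiv), TMEDA, THF, −78 to 0 °C; CO2, −78 °C to rt; then 3 M HCl, THF, 50 °C
Reagents that add atoms: carbon dioxide, O=C=O
Why: Directed ortho-metalation: after both hydroxyl groups are deprotonated, the third equivalent of n-BuLi lithiates one of the two symmetry-equivalent ring CH positions (each flanked by an OMOM and a CH2OLi group), carboxylation gives a 2-(hydroxymethyl)benzoic acid, and aqueous acid lactonises it to the phthalide and hydrolyses both MOM acetals, so every ring B carbon is in place.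

Step 4
Reactants: 6 4,7-dihydroxy-6-(hydroxymethyl)-2-benzofuran-1(3H)-one
Product: 7 phthalide acetonide (CMe2 bridging the 7-O and the 6-CH2O, 4-OH free)
Conditions: 2,2-dimethoxypropane, pyridinium p-toluenesulfonate (cat.), acetone, rt
Reagents that add atoms: 2,2-dimethoxypropane, COC(C)(C)OC
Why: Acid-catalysed transacetalisation: only the 7-OH has an ortho CH2OH with which it can form a six-membered 1,3-dioxine, so one acetonide masks that phenol and the primary alcohol and leaves the 4-OH as the only nucleophile.

Step 5
Reactants: 8 3-fluoro-5-methylphenol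
Product: 9 4-bromo-3-fluoro-5-methylphenol
Conditions: NBS, MeCN, −20 to 0 °C
Reagents that add atoms: N-bromosuccinimide, O=C1CCC(=O)N1Br
Why: Electrophilic aromatic bromination with NBS in MeCN is para-selective for phenols, and the para position (between F and CH3) is the one that later carries the lactone carboxyl group.

Step 6
Reactants: 9 4-bromo-3-fluoro-5-methylphenol
Product: 10 5-(benzyloxy)-2-bromo-1-fluoro-3-methylbenzene
Conditions: BnBr, K2CO3, DMF, rt
Reagents that add atoms: benzyl bromide, BrCc1ccccc1
Why: Williamson etherification of the phenoxide installs a benzyl group that is removed by hydrogenolysis at the end.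

Step 7
Reactants: 10 5-(benzyloxy)-2-bromo-1-fluoro-3-methylbenzene
Product: 12 benzyl 6-(benzyloxy)-3-bromo-2-fluoro-4-methylbenzoate, via aryllithium 11 (not isolated)
Conditions: 2,2,6,6-tetramethylpiperidine, n-BuLi, THF, −78 °C; then ClCO2Bn, −78 °C to rt
Reagents that add atoms: benzyl chloroformate, O=C(Cl)OCc1ccccc1
Why: Directed ortho-metalation: the lithium amide removes the ring proton flanked by F and OBn (the most acidic one) without bromine–lithium exchange, the aryllithium is held at −78 °C to prevent loss of LiF, and acylation by the chloroformate gives the benzyl ester.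

Step 8
Reactants: 12 benzyl 6-(benzyloxy)-3-bromo-2-fluoro-4-methylbenzoate
Product: 14 1-benzyl 3-tert-butyl 6-(benzyloxy)-2-fluoro-4-methylbenzene-1,3-dicarboxylate, via arylmagnesium chloride 13 (not isolated)
Conditions: i-PrMgCl·LiCl, THF, −15 to 0 °C; then Boc2O, 0 °C to rt
Reagents that add atoms: di-tert-butyl dicarbonate, CC(C)(C)OC(=O)OC(=O)OC(C)(C)C
Why: Halogen–magnesium exchange, accelerated by the ortho fluorine and tolerated by the doubly ortho-substituted benzyl ester, gives an arylmagnesium chloride that Boc2O acylates to the tert-butyl ester, which differentiates the two carboxyl groups.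

Step 9
Reactants: 7 phthalide acetonide; 14 1-benzyl 3-tert-butyl 6-(benzyloxy)-2-fluoro-4-methylbenzene-1,3-dicarboxylate
Product: 15 diaryl ether (ring A diester joined through oxygen to C-4 of the phthalide acetonide)
Conditions: Cs2CO3, DMSO, 70 °C
Reagents that add atoms: none
Why: Nucleophilic aromatic substitution (addition–elimination): the fluoride sits between two ortho ester groups that stabilise the Meisenheimer intermediate, and the caesium phenoxide of 7 is the only nucleophile because the acetonide masks the other two hydroxyl groups.

Step 10
Reactants: 15 diaryl ether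
Product: 16 4-(benzyloxy)-3-(benzyloxycarbonyl)-2-{[7-hydroxy-6-(hydroxymethyl)-1-oxo-1,3-dihydro-2-benzofuran-4-yl]oxy}-6-methylbenzoic acid
Conditions: TFA/CH2Cl2/H2O (10:10:1), 0 °C to rt
Reagents that add atoms: none
Why: Acidolysis: TFA cleaves the tert-butyl ester through the tert-butyl cation and the aqueous acid hydrolyses the acetonide, while the benzyl ester, the benzyl ether and the phthalide are stable, so the carboxylic acid and the ring B phenol needed for the key step are released in one operation.

Step 11
Reactants: 16 diaryl ether acid
Product: 18 O-benzyl conneotricone benzyl ester, via spiro lactone ketal 17 (not isolated)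
Conditions: PhI(OCOCF3)2 (1.05 equiv), (CF3)2CHOH, 4 Å molecular sieves, 0 °C to rt
Reagents that add atoms: none
Why: PhI(OCOCF3)2 exchanges a trifluoroacetate for the ring B phenol and loses PhI to give a phenoxenium ion whose charge is best stabilised at the para carbon bearing the aryloxy oxygen; the ring A carboxylic acid adds there (six-membered spiro ring, 6-endo-trig on the aryloxy-oxocarbenium) to give the spiro 1,3-benzodioxin-4-one quinone ketal 17. The liberated CF3CO2H protonates the dienone, the lactone carbonyl oxygen adds to the adjacent unsubstituted β-carbon (5-exo-trig, a 1,3-dioxolan-2-ylium bridge), the ketal C–O bond breaks and proton loss rearomatises ring B, so the six-membered spiro ring expands to the seven-membered ring C by a net 1,2-acyloxy shift. The closest known reaction types are the oxidative spirolactonisation of para-oxygenated phenols with hypervalent iodine reagents and the acid-induced 1,2-acyloxy shift of quinol esters (a dienone–phenol rearrangement), the oxidative route from 2-(4-hydroxyaryloxy)benzoic acids to this ring system. The step needs oxidation of ring B only (it holds the only free phenol; ring A is benzylated and acceptor-substituted), capture at the para carbon (both ortho carbons are substituted) and migration to the correct neighbour (the other neighbour is the quaternary ring-fusion carbon, from which no proton can be lost, so only the CH carbon leads to an arene). The spiro carbon of 17 is a transient racemic stereocentre erased on rearomatisation, and water must be excluded because hydrolysis of 17 would cleave the diaryl ether.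

Step 12
Reactants: 18 O-benzyl conneotricone benzyl ester
Product: 19 conneotricone
Conditions: H2 (1 atm), 10% Pd/C, EtOAc, rt
Reagents that add atoms: none
Why: Catalytic hydrogenolysis cleaves the benzyl ester and the aryl benzyl ether under neutral conditions at ambient pressure, under which the primary benzylic alcohol, the phthalide and the aryl ester of ring C should be retained.

Compound list
1 | diethyl 2,5-dihydroxyterephthalate | CCOC(=O)c1cc(O)c(C(=O)OCC)cc1O | starting material
2 | diethyl 2,5-bis(methoxymethoxy)benzene-1,4-dicarboxylate | CCOC(=O)c1cc(OCOC)c(C(=O)OCC)cc1OCOC | intermediate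
3 | [2,5-bis(methoxymethoxy)-1,4-phenylene]dimethanol | OCc1cc(OCOC)c(CO)cc1OCOC | intermediate
4 | trilithiated diol (both alkoxides and the ring carbon between OMOM and CH2OLi; not isolated) | [Li]OCc1cc(OCOC)c(CO[Li])c([Li])c1OCOC | intermediate
5 | 3,6-bis(hydroxymethyl)-2,5-bis(methoxymethoxy)benzoic acid (not isolated) | OCc1cc(OCOC)c(CO)c(C(=O)O)c1OCOC | intermediate
6 | 4,7-dihydroxy-6-(hydroxymethyl)-2-benzofuran-1(3H)-one | O=C1OCc2c(O)cc(CO)c(O)c12 | intermediate
7 | phthalide acetonide: acetonide of 6 in which CMe2 bridges the 7-O and the 6-CH2O (a 2,2-dimethyl-4H-1,3-benzodioxine fused to the lactone), 4-OH free | O=C1OCc2c(O)cc3c(c12)OC(C)(C)OC3 | intermediate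
8 | 3-fluoro-5-methylphenol | Cc1cc(O)cc(F)c1 | starting material
9 | 4-bromo-3-fluoro-5-methylphenol | Cc1cc(O)cc(F)c1Br | intermediate
10 | 5-(benzyloxy)-2-bromo-1-fluoro-3-methylbenzene | Cc1cc(OCc2ccccc2)cc(F)c1Br | intermediate
11 | [6-(benzyloxy)-3-bromo-2-fluoro-4-methylphenyl]lithium (not isolated) | [Li]c1c(F)c(Br)c(C)cc1OCc1ccccc1 | intermediate
12 | benzyl 6-(benzyloxy)-3-bromo-2-fluoro-4-methylbenzoate | Cc1cc(OCc2ccccc2)c(C(=O)OCc2ccccc2)c(F)c1Br | intermediate
13 | arylmagnesium chloride from 12 (Mg in place of Br; not isolated) | Cc1cc(OCc2ccccc2)c(C(=O)OCc2ccccc2)c(F)c1[Mg]Cl | intermediate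
14 | 1-benzyl 3-tert-butyl 6-(benzyloxy)-2-fluoro-4-methylbenzene-1,3-dicarboxylate | Cc1cc(OCc2ccccc2)c(C(=O)OCc2ccccc2)c(F)c1C(=O)OC(C)(C)C | intermediate
15 | diaryl ether: 14 with F replaced by the 4-O of phthalide acetonide 7 | Cc1cc(OCc2ccccc2)c(C(=O)OCc2ccccc2)c(Oc2cc3c(c4c2COC4=O)OC(C)(C)OC3)c1C(=O)OC(C)(C)C | intermediate
16 | 4-(benzyloxy)-3-(benzyloxycarbonyl)-2-{[7-hydroxy-6-(hydroxymethyl)-1-oxo-1,3-dihydro-2-benzofuran-4-yl]oxy}-6-methylbenzoic acid | Cc1cc(OCc2ccccc2)c(C(=O)OCc2ccccc2)c(Oc2cc(CO)c(O)c3c2COC3=O)c1C(=O)O | intermediate
17 | spiro lactone ketal (racemic, not isolated): the former para carbon of ring B carries the diaryl ether oxygen and the ring A carboxylate oxygen within a 1,3-benzodioxin-4-one; ring B is a cyclohexa-2,5-dienone fused to the butenolide | Cc1cc(OCc2ccccc2)c(C(=O)OCc2ccccc2)c2c1C(=O)OC1(O2)C=C(CO)C(=O)C2=C1COC2=O | intermediate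
18 | O-benzyl conneotricone benzyl ester (ring A OH as benzyl ether, ring A CO2H as benzyl ester) | Cc1cc(OCc2ccccc2)c(C(=O)OCc2ccccc2)c2c1C(=O)Oc1c(CO)c(O)c3c(c1O2)COC3=O | intermediate
19 | conneotricone | Cc1cc(O)c(C(=O)O)c2c1C(=O)Oc1c(CO)c(O)c3c(c1O2)COC3=O | target

Total step count: 12. Longest linear sequence: 8 steps (steps 1–4 or steps 5–8, followed by steps 9–12).

Steps most likely to fail

Step 11. The phenoxenium ion may be intercepted by the neighbouring hydroxymethyl oxygen (spiro-epoxide formation) or by traces of water, which would cleave the diaryl ether as a quinone; alternatively the spiro ketal may resist the acyloxy shift. The fallback places a halogen on the ring B carbon beforehand and forms the same aryl C–O bond by an Ullmann-type lactonisation. It sets out from 7: NBS in MeCN at 0 °C should brominate the only free ring position, ortho to the free phenol, to give the 5-bromo phthalide acetonide F1. SNAr with 14 (Cs2CO3, DMSO, 80 °C) should give the bromo diaryl ether F2, and TFA/CH2Cl2/H2O should release the bromo hydroxy acid F3. Intramolecular O-arylation of the carboxylate with the aryl bromide (CuI, 1,10-phenanthroline, Cs2CO3, toluene/DMF, 100 °C) then returns to the route at 18.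

Step 9. Addition to the fluoride may be sluggish because both activating esters are twisted out of conjugation, and at the temperature then needed the phenoxide may instead dealkylate the benzyl ester. The fallback uses a small, coplanar formyl group as the second activator. It sets out from 12: exchange with i-PrMgCl·LiCl (via 13) and quenching with DMF should give benzyl 6-(benzyloxy)-2-fluoro-3-formyl-4-methylbenzoate F4. SNAr with 7 (K2CO3, DMF, 50 °C) should give the formyl diaryl ether F5. Pinnick oxidation (NaClO2, NaH2PO4, 2-methyl-2-butene, t-BuOH/H2O) should give the acid acetonide F6, and 1 M HCl in THF removes the acetonide and returns to the route at 16.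

Step 3. Ring lithiation of the poorly soluble dilithium dialkoxide may be incomplete or go twice, and formaldehyde released during MOM hydrolysis may condense with the electron-rich phenol. The fallback replaces the metalation by a palladium-catalysed carbonylation. It sets out from 3: NBS (1 equiv) in MeCN at 0 °C should give [3-bromo-2,5-bis(methoxymethoxy)-1,4-phenylene]dimethanol F7 (the two ring positions are equivalent and the first bromine deactivates the ring). Carbonylative lactonisation with the ortho CH2OH (Pd(OAc)2, Xantphos, CO 1 atm, Et3N, toluene, 90 °C) should give 6-(hydroxymethyl)-4,7-bis(methoxymethoxy)-2-benzofuran-1(3H)-one F8. Brief treatment with 3 M HCl in THF at rt then removes the MOM groups and returns to the route at 6.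

Further compounds
F1 | step 11 | 5-bromo phthalide acetonide (7 brominated ortho to the free OH) | O=C1OCc2c(O)c(Br)c3c(c12)OC(C)(C)OC3
F2 | step 11 | bromo diaryl ether (15 with Br on the ring B CH carbon) | Cc1cc(OCc2ccccc2)c(C(=O)OCc2ccccc2)c(Oc2c(Br)c3c(c4c2COC4=O)OC(C)(C)OC3)c1C(=O)OC(C)(C)C
F3 | step 11 | bromo hydroxy acid (16 with Br on the ring B CH carbon) | Cc1cc(OCc2ccccc2)c(C(=O)OCc2ccccc2)c(Oc2c(Br)c(CO)c(O)c3c2COC3=O)c1C(=O)O
F4 | step 9 | benzyl 6-(benzyloxy)-2-fluoro-3-formyl-4-methylbenzoate | Cc1cc(OCc2ccccc2)c(C(=O)OCc2ccccc2)c(F)c1C=O
F5 | step 9 | formyl diaryl ether (15 with CHO in place of CO2t-Bu) | Cc1cc(OCc2ccccc2)c(C(=O)OCc2ccccc2)c(Oc2cc3c(c4c2COC4=O)OC(C)(C)OC3)c1C=O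
F6 | step 9 | acid acetonide (15 with CO2H in place of CO2t-Bu) | Cc1cc(OCc2ccccc2)c(C(=O)OCc2ccccc2)c(Oc2cc3c(c4c2COC4=O)OC(C)(C)OC3)c1C(=O)O
F7 | step 3 | [3-bromo-2,5-bis(methoxymethoxy)-1,4-phenylene]dimethanol | OCc1cc(OCOC)c(CO)c(Br)c1OCOC
F8 | step 3 | 6-(hydroxymethyl)-4,7-bis(methoxymethoxy)-2-benzofuran-1(3H)-one | O=C1OCc2c(OCOC)cc(CO)c(OCOC)c12
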